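The plan disconnects the bond between the benzylic methine carbon shared by the tetralin, lactone and seven-membered rings and the oxygen-bearing carbon flanked by the lactone oxygen and the cycloheptenone carbonyl. The first carbon is β to the lactone carbonyl, the second α to the ketone, so the bond is a Michael retron within a 1,5-dicarbonyl array. The precursor is a 3,4-dihydro-2-naphthoate whose quaternary carbon carries a (Z)-4-acetoxy-3-oxobutenyl arm; base unmasks the α-hydroxy enone, closes the cycloheptenone by intramolecular Michael addition and the γ-lactone by acyl transfer, setting three stereocentres. The quaternary centre comes from a CBS reduction relayed by a [2,3]-sigmatropic shift.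

Key step: step 11

Remark: in step 5 the oxazaborolidine enantiomer that leads to the (R)-alcohol is assigned by a test reaction.

Step 1
Reactants: 1 ethylbenzene; 2 5,5-dimethyldihydrofuran-2(3H)-one
Product: 4 7-ethyl-4,4-dimethyl-3,4-dihydronaphthalen-1(2H)-one, via 4-(4-ethylphenyl)-4-methylpentanoic acid 3 (not isolated)
Conditions: AlCl3 (3 equiv), ethylbenzene (5 equiv), 1,2-dichloroethane, 0 → 50 °C
Reagents that add atoms: none
Why: Friedel–Crafts alkylation by the tertiary cation from the lactone should go para to ethyl, and the tethered acid then closes ortho to the new quaternary carbon (Friedel–Crafts acylation), which fixes the arene pattern; no stereocentre is formed.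

Step 2
Reactants: 4 7-ethyl-4,4-dimethyl-3,4-dihydronaphthalen-1(2H)-one
Product: 5 methyl 7-ethyl-4,4-dimethyl-1-oxo-1,2,3,4-tetrahydronaphthalene-2-carboxylate (racemic, partly enolised)
Conditions: NaH (2.5 equiv), (MeO)2CO, THF, reflux; aq. HCl
Reagents that add atoms: dimethyl carbonate, COC(=O)OC
Why: Claisen-type C-methoxycarbonylation of the ketone enolate, driven by deprotonation of the β-keto ester that forms.

Step 3
Reactants: 5 methyl 7-ethyl-4,4-dimethyl-1-oxo-1,2,3,4-tetrahydronaphthalene-2-carboxylate
Product: 6 methyl 7-ethyl-4,4-dimethyl-1-oxo-1,4-dihydronaphthalene-2-carboxylate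
Conditions: DDQ (1.2 equiv), 1,4-dioxane, 25 → 60 °C
Reagents that add atoms: none
Why: DDQ dehydrogenation of the enolised β-keto ester should give the alkylidene β-keto ester; the quaternary C-4 blocks aromatisation to a naphthol.

Step 4
Reactants: 6 methyl 7-ethyl-4,4-dimethyl-1-oxo-1,4-dihydronaphthalene-2-carboxylate
Product: 9 methyl 7-ethyl-3,4,4-trimethyl-1-oxo-1,4-dihydronaphthalene-2-carboxylate, via lithium enolate 7 (not isolated), via α-phenylselanyl β-keto ester 8 (not isolated)
Conditions: MeLi (2.4 equiv), CuI (1.2 equiv), Et2O, −78 → −30 °C; PhSeCl, THF, −78 → 0 °C; then mCPBA, CH2Cl2, −78 °C → rt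
Reagents that add atoms: lithium dimethylcuprate, [Li+].C[Cu-]C
Why: Cuprate conjugate addition to the doubly activated alkene, selenenylation of the enolate and selenoxide syn-elimination toward the only β-hydrogen should reinstall the enone with the C-3 methyl in place; the transient stereocentres vanish.

Step 5
Reactants: 9 methyl 7-ethyl-3,4,4-trimethyl-1-oxo-1,4-dihydronaphthalene-2-carboxylate
Product: 10 methyl (R)-7-ethyl-1-hydroxy-3,4,4-trimethyl-1,4-dihydronaphthalene-2-carboxylate
Conditions: 2-methyl-CBS-oxazaborolidine (20 mol%, the enantiomer that delivers the drawn configuration), catecholborane (1.5 equiv), toluene, −78 °C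
Reagents that add atoms: none
Why: CBS reduction delivers hydride 1,2 within the ketone–oxazaborolidine–borane complex, so the catalyst sets the carbinol centre; the ring-locked s-trans enone disfavours conjugate reduction.

Step 6
Reactants: 10 methyl (R)-7-ethyl-1-hydroxy-3,4,4-trimethyl-1,4-dihydronaphthalene-2-carboxylate
Product: 12 methyl (S)-3-(dimethylcarbamoyl)-7-ethyl-3,4,4-trimethyl-3,4-dihydronaphthalene-2-carboxylate, via mixed amide acetal 11 (not isolated)
Conditions: Me2NCH(OMe)2 (5 equiv), xylene, 150 °C, sealed vessel, 4 Å sieves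
Reagents that add atoms: N,N-dimethylformamide dimethyl acetal, COC(OC)N(C)C
Why: Acetal exchange and loss of methanol give an allyloxy(dimethylamino)carbene whose [2,3]-sigmatropic shift (amide acetal homologation of allylic alcohols) is suprafacial, so the carbamoyl carbon should arrive at C-3 on the face that held the C–O bond and relay the carbinol chirality to the quaternary centre.

Step 7
Reactants: 12 methyl (S)-3-(dimethylcarbamoyl)-7-ethyl-3,4,4-trimethyl-3,4-dihydronaphthalene-2-carboxylate
Product: 13 methyl (S)-7-ethyl-3-formyl-3,4,4-trimethyl-3,4-dihydronaphthalene-2-carboxylate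
Conditions: Cp2Zr(H)Cl (1.8 equiv), THF, 25 °C; wet silica gel
Reagents that add atoms: none
Why: The Schwartz reagent should reduce the tertiary amide chemoselectively (hydrozirconation of the amide carbonyl, hemiaminal collapse on work-up) and leave the ester; the aldehyde has no α-hydrogen, so the quaternary centre cannot epimerise.

Step 8
Reactants: 13 methyl (S)-7-ethyl-3-formyl-3,4,4-trimethyl-3,4-dihydronaphthalene-2-carboxylate
Product: 14 methyl (S)-7-ethyl-3-ethynyl-3,4,4-trimethyl-3,4-dihydronaphthalene-2-carboxylate
Conditions: MeC(O)C(N2)P(O)(OMe)2 (1.5 equiv), K2CO3 (2 equiv), MeOH, 0 °C → rt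
Reagents that add atoms: dimethyl (1-diazo-2-oxopropyl)phosphonate, CC(=O)C(=[N+]=[N-])P(=O)(OC)OC
Why: Ohira–Bestmann (Seyferth–Gilbert) homologation of a non-enolisable aldehyde under carbonate in methanol, to which the methyl ester is inert.

Step 9
Reactants: 14 methyl (S)-7-ethyl-3-ethynyl-3,4,4-trimethyl-3,4-dihydronaphthalene-2-carboxylate; 15 acetoxyacetyl chloride
Product: 16 methyl (S)-3-(4-acetoxy-3-oxobut-1-yn-1-yl)-7-ethyl-3,4,4-trimethyl-3,4-dihydronaphthalene-2-carboxylate
Conditions: PdCl2(PPh3)2 (2 mol%), CuI (4 mol%), Et3N (1.3 equiv), THF, 0 °C → rt, acid chloride added last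
Reagents that add atoms: none
Why: Acyl Sonogashira coupling (oxidative addition of the acid chloride to zerovalent palladium, transmetalation from the copper acetylide, reductive elimination) at the unhindered alkyne terminus.

Step 10
Reactants: 16 methyl (S)-3-(4-acetoxy-3-oxobut-1-yn-1-yl)-7-ethyl-3,4,4-trimethyl-3,4-dihydronaphthalene-2-carboxylate
Product: 17 methyl (S,Z)-3-(4-acetoxy-3-oxobut-1-en-1-yl)-7-ethyl-3,4,4-trimethyl-3,4-dihydronaphthalene-2-carboxylate
Conditions: H2 (1 atm), Pd/CaCO3 poisoned with Pb(OAc)2 (Lindlar catalyst), quinoline, EtOAc, rt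
Reagents that add atoms: none
Why: Lindlar semihydrogenation adds hydrogen syn to the ynone and should give the (Z)-enone; the trisubstituted conjugated ring alkene is not reduced.

Step 11
Reactants: 17 methyl (S,Z)-3-(4-acetoxy-3-oxobut-1-en-1-yl)-7-ethyl-3,4,4-trimethyl-3,4-dihydronaphthalene-2-carboxylate
Product: 20 debromosalimabromide, via α-hydroxy enone 18 (not isolated), via bridged hydroxy keto ester 19 (not isolated)
Conditions: K2CO3 (0.5 equiv), MeOH, 0 °C → rt; solvent exchanged for toluene, DBU (0.3 equiv), 60 °C
Reagents that add atoms: none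
Why: Methanolysis of the acetate frees α-hydroxy enone 18, whose cross-conjugated enediolate (the CH2OH carbon is the only enolisable position, since the other α-carbon is sp2 and the γ-carbon quaternary) should add to the benzylic β-carbon of the aryl-conjugated enoate in a 7-endo-trig Michael closure of the cycloheptenone, after which the ester enolate is protonated and the hydroxyl acylates on the methyl ester (5-exo-trig) to give the γ-lactone. The closest known reaction type is the base-mediated intramolecular Michael addition of an α-hydroxy ketone donor to an enoate followed by lactonisation (Michael/lactonisation domino). The benzylic stereocentre is controlled by the tether, because the (Z)-arm on the quaternary carbon can reach the alkene only from its own face, so the new bond is cis to it. The carbinol centre (α to the ketone) and the centre α to the ester are both epimerisable under the conditions and only the all-cis isomer can lactonise, so lactonisation is a thermodynamic sink that also pulls the reversible conjugate addition forward. The step needs the (Z)-enone geometry, secured by the Lindlar reduction and by the hindered β-carbon that resists addition–elimination isomerisation, and it needs lactone closure over methanolysis, secured by removing methanol in the second stage.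

Step 12
Reactants: 20 debromosalimabromide
Product: 22 salimabromide, via monobromide 21 (not isolated)
Conditions: NBS (2.3 equiv), CF3CO2H, H2SO4 (0.3 equiv), 0 °C → rt, dark
Reagents that add atoms: N-bromosuccinimide, O=C1CCC(=O)N1Br
Why: Electrophilic aromatic bromination should go first ortho to ethyl and para to the benzylic methine, then to the other position ortho to ethyl (the only remaining site activated by two alkyl groups, the last C–H being flanked by bromine and the quaternary carbon); the protonated enone and the bridgehead lactone do not enolise.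

Compound list
1 | ethylbenzene | CCc1ccccc1 | starting material
2 | 5,5-dimethyldihydrofuran-2(3H)-one | CC1(C)CCC(=O)O1 | starting material
3 | 4-(4-ethylphenyl)-4-methylpentanoic acid | CCc1ccc(cc1)C(C)(C)CCC(=O)O | intermediate (not isolated)
4 | 7-ethyl-4,4-dimethyl-3,4-dihydronaphthalen-1(2H)-one | CCc1ccc2c(c1)C(=O)CCC2(C)C | intermediate
5 | methyl 7-ethyl-4,4-dimethyl-1-oxo-1,2,3,4-tetrahydronaphthalene-2-carboxylate | CCc1ccc2c(c1)C(=O)C(C(=O)OC)CC2(C)C | intermediate
6 | methyl 7-ethyl-4,4-dimethyl-1-oxo-1,4-dihydronaphthalene-2-carboxylate | CCc1ccc2c(c1)C(=O)C(C(=O)OC)=CC2(C)C | intermediate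
7 | lithium enolate of methyl 7-ethyl-3,4,4-trimethyl-1-oxo-1,2,3,4-tetrahydronaphthalene-2-carboxylate | CCc1ccc2c(c1)C([O-])=C(C(=O)OC)C(C)C2(C)C.[Li+] | intermediate (not isolated)
8 | methyl 7-ethyl-3,4,4-trimethyl-1-oxo-2-(phenylselanyl)-1,2,3,4-tetrahydronaphthalene-2-carboxylate (stereoisomer mixture) | CCc1ccc2c(c1)C(=O)C([Se]c3ccccc3)(C(=O)OC)C(C)C2(C)C | intermediate (not isolated)
9 | methyl 7-ethyl-3,4,4-trimethyl-1-oxo-1,4-dihydronaphthalene-2-carboxylate | CCc1ccc2c(c1)C(=O)C(C(=O)OC)=C(C)C2(C)C | intermediate
10 | methyl (R)-7-ethyl-1-hydroxy-3,4,4-trimethyl-1,4-dihydronaphthalene-2-carboxylate | CCc1ccc2c(c1)[C@@H](O)C(C(=O)OC)=C(C)C2(C)C | intermediate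
11 | mixed amide acetal of 10 (O-[(dimethylamino)(methoxy)methyl] ether) | CCc1ccc2c(c1)[C@@H](OC(OC)N(C)C)C(C(=O)OC)=C(C)C2(C)C | intermediate (not isolated)
12 | methyl (S)-3-(dimethylcarbamoyl)-7-ethyl-3,4,4-trimethyl-3,4-dihydronaphthalene-2-carboxylate | CCc1ccc2c(c1)C=C(C(=O)OC)[C@@](C)(C(=O)N(C)C)C2(C)C | intermediate
13 | methyl (S)-7-ethyl-3-formyl-3,4,4-trimethyl-3,4-dihydronaphthalene-2-carboxylate | CCc1ccc2c(c1)C=C(C(=O)OC)[C@@](C)(C=O)C2(C)C | intermediate
14 | methyl (S)-7-ethyl-3-ethynyl-3,4,4-trimethyl-3,4-dihydronaphthalene-2-carboxylate | CCc1ccc2c(c1)C=C(C(=O)OC)[C@@](C)(C#C)C2(C)C | intermediate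
15 | acetoxyacetyl chloride | CC(=O)OCC(Cl)=O | starting material
16 | methyl (S)-3-(4-acetoxy-3-oxobut-1-yn-1-yl)-7-ethyl-3,4,4-trimethyl-3,4-dihydronaphthalene-2-carboxylate | CCc1ccc2c(c1)C=C(C(=O)OC)[C@@](C)(C#CC(=O)COC(C)=O)C2(C)C | intermediate
17 | methyl (S,Z)-3-(4-acetoxy-3-oxobut-1-en-1-yl)-7-ethyl-3,4,4-trimethyl-3,4-dihydronaphthalene-2-carboxylate | CCc1ccc2c(c1)C=C(C(=O)OC)[C@@](C)(/C=C\C(=O)COC(C)=O)C2(C)C | intermediate
18 | methyl (S,Z)-7-ethyl-3-(4-hydroxy-3-oxobut-1-en-1-yl)-3,4,4-trimethyl-3,4-dihydronaphthalene-2-carboxylate | CCc1ccc2c(c1)C=C(C(=O)OC)[C@@](C)(/C=C\C(=O)CO)C2(C)C | intermediate (not isolated)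
19 | bridged hydroxy keto ester (Michael adduct, all-cis, benzo-fused bicyclo[4.3.1]decenone methyl ester) | CCc1ccc2c(c1)[C@@H]1[C@@H](C(=O)OC)[C@@](C)(C=CC(=O)[C@H]1O)C2(C)C | intermediate (not isolated)
20 | debromosalimabromide (the target without its two bromine atoms) | CCc1ccc2c(c1)[C@H]1[C@@H]3OC(=O)[C@H]1[C@@](C)(C=CC3=O)C2(C)C | intermediate
21 | monobromide (bromine ortho to ethyl, para to the benzylic methine) | CCc1c(Br)cc2c(c1)[C@H]1[C@@H]3OC(=O)[C@H]1[C@@](C)(C=CC3=O)C2(C)C | intermediate (not isolated)
22 | salimabromide | CCc1c(Br)cc2c(c1Br)[C@H]1[C@@H]3OC(=O)[C@H]1[C@@](C)(C=CC3=O)C2(C)C | target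

Total step count: 12. Longest linear sequence: 12 steps (from ethylbenzene).

Steps most likely to fail

Step 11 (key step). The conjugate addition to the weakly electrophilic α-substituted aryl enoate may stay on the open-chain side of a reversible equilibrium, or the (Z)-enone may isomerise by reversible methoxide addition before closure. The fallback sets out from 17: the methanolysis is stopped at 0 °C and hydroxy enone 18 is isolated. Silylation (TMSOTf, Et3N, CH2Cl2, −78 °C) should give the bis(trimethylsilyl) enediol ether F1. TiCl4 in CH2Cl2 at −78 °C should then promote an intramolecular Mukaiyama–Michael addition onto the Lewis-acid-activated enoate, forming the same bond without a free enolate. Acidic methanol (p-TsOH) followed by warming in toluene should remove silicon and close the lactone, so the fallback comes back to the route at 20.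

Step 6. Thermal ionisation or 1,4-elimination of the benzylic, allylic amide acetal may outrun carbene formation, with loss of material or of optical purity. The fallback sets out from 10: esterification with 2-(tert-butyldimethylsilyloxy)acetic acid (DCC, DMAP, CH2Cl2) should give glycolate ester F2. An Ireland–Claisen rearrangement (LiHMDS, TMSCl, THF, −78 °C → rt) should transfer the two-carbon unit suprafacially to give α-silyloxy acid F3. TBAF should free α-hydroxy acid F4, and Pb(OAc)4 in benzene should cleave it oxidatively with loss of CO2 to aldehyde 13, where the fallback rejoins the route.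

Step 9. Dehydrochlorination of acetoxyacetyl chloride to acetoxyketene by the amine may be faster than oxidative addition to palladium, consuming the acid chloride. The fallback sets out from 14: deprotonation with LiHMDS (THF, −78 °C) and addition to (tert-butyldimethylsilyloxy)acetaldehyde should give propargylic alcohol F5. Dess–Martin oxidation should give ynone F6, and Lindlar semihydrogenation should give (Z)-enone F7. TBAF buffered with AcOH should remove silicon to give hydroxy enone 18, which is carried on under the base conditions of step 11; the fallback comes back to the route at 18.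

Further compounds
F1 | step 11 | methyl (S)-3-[(1Z)-3,4-bis(trimethylsilyloxy)buta-1,3-dien-1-yl]-7-ethyl-3,4,4-trimethyl-3,4-dihydronaphthalene-2-carboxylate | CCc1ccc2c(c1)C=C(C(=O)OC)[C@@](C)(/C=C\C(O[Si](C)(C)C)=CO[Si](C)(C)C)C2(C)C
F2 | step 6 | methyl (R)-1-[2-(tert-butyldimethylsilyloxy)acetoxy]-7-ethyl-3,4,4-trimethyl-1,4-dihydronaphthalene-2-carboxylate | CCc1ccc2c(c1)[C@@H](OC(=O)CO[Si](C)(C)C(C)(C)C)C(C(=O)OC)=C(C)C2(C)C
F3 | step 6 | 2-(tert-butyldimethylsilyloxy)-2-[(S)-7-ethyl-2-(methoxycarbonyl)-3,4,4-trimethyl-3,4-dihydronaphthalen-3-yl]acetic acid | CCc1ccc2c(c1)C=C(C(=O)OC)[C@@](C)(C(O[Si](C)(C)C(C)(C)C)C(=O)O)C2(C)C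
F4 | step 6 | 2-[(S)-7-ethyl-2-(methoxycarbonyl)-3,4,4-trimethyl-3,4-dihydronaphthalen-3-yl]-2-hydroxyacetic acid | CCc1ccc2c(c1)C=C(C(=O)OC)[C@@](C)(C(O)C(=O)O)C2(C)C
F5 | step 9 | methyl (S)-3-[4-(tert-butyldimethylsilyloxy)-3-hydroxybut-1-yn-1-yl]-7-ethyl-3,4,4-trimethyl-3,4-dihydronaphthalene-2-carboxylate | CCc1ccc2c(c1)C=C(C(=O)OC)[C@@](C)(C#CC(O)CO[Si](C)(C)C(C)(C)C)C2(C)C
F6 | step 9 | methyl (S)-3-[4-(tert-butyldimethylsilyloxy)-3-oxobut-1-yn-1-yl]-7-ethyl-3,4,4-trimethyl-3,4-dihydronaphthalene-2-carboxylate | CCc1ccc2c(c1)C=C(C(=O)OC)[C@@](C)(C#CC(=O)CO[Si](C)(C)C(C)(C)C)C2(C)C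
F7 | step 9 | methyl (S,Z)-3-[4-(tert-butyldimethylsilyloxy)-3-oxobut-1-en-1-yl]-7-ethyl-3,4,4-trimethyl-3,4-dihydronaphthalene-2-carboxylate | CCc1ccc2c(c1)C=C(C(=O)OC)[C@@](C)(/C=C\C(=O)CO[Si](C)(C)C(C)(C)C)C2(C)C
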